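## The problem

The target joins a 2,2-dimethyl-2H-chromene (pyran ring A fused to benzene ring B) through one CH2 group to C3 of a 6-ethyl-4-hydroxy-5-methyl-2-pyranone (ring C). Ring B is hexasubstituted: O1 at C8a, the ring A carbon at C4a, hydroxyls at C5 and C7, the bridge at C6 and the (S)-2-methylbutanoyl group at C8. Its parent is phloroglucinol (1), whose three CH positions are equivalent, so the real task is to place three different carbon substituents on C4a, C6 and C8 one at a time without statistical mixtures or phenol differentiation. The only stereocentre is the α-carbon of the aryl ketone; no other stereo element can control it, and it can epimerize by enolization, so it should come from the chiral pool, enter late and see no base. The C3=C4 bond of ring A is an electron-rich styrene that is sensitive to acid, the lactone of ring C opens with hard nucleophiles, the CH2 bridge between two enol-like rings can cleave under forcing acid or base, and the phloroglucinol ring oxidizes easily. The enabling feature is that C6 lies between the oxygen-bearing carbons C5 and C7. One oxidation level below the arene, in a 7-silyloxy-7,8-dihydro-2H-chromen-5(6H)-one, C5 is a ketone, C4a=C8a–O1 is a vinylogous ester, and C6 is the only α′ carbon and therefore the only site of kinetic enolization. The two extra hydrogens of that dihydro ring are exactly those needed to bring an aldehyde carbon down to the bridge CH2, so aldol condensation at C6 and a double-bond shift can deliver the arene with all three oxygens and no external oxidant or reductant.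

## Retrosynthesis

**C8–acyl bond.** The bond from C8 to the ketone carbon is cut last: 24 goes back to triol 21 and acid chloride 23, made from commercial (S)-acid 22. C8 is the only unsubstituted carbon of ring B in 21, ortho to O1 and 7-OH and para to 5-OH, so there is no regiochemical question. Placing the acyl group earlier would make C8–H the most acidic proton of the dihydro series, which would spoil the enolate regiochemistry, and would carry the labile stereocentre through strong base and fluoride. The forward reaction must be an electrophilic acylation mild enough for the ring A double bond and for the configuration.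

**Protecting groups.** Triol 21 goes back to 19, which carries an aryl silyl ether at O7 and a 2-(trimethylsilyl)ethyl ether on the pyranone oxygen. No skeletal bond is cut. Both groups are chosen to leave with fluoride in one operation; an acetal on the pyranone would need a separate acid step and would be more labile in the isomerization.

**Isoaromatization.** Phenol 19 is an isomer of the exocyclic enone 17: the C7 hydrogen moves to the bridge carbon and a C8 hydrogen to O5. This makes the aromatic ring B reachable from a non-aromatic ring in which C4a, C6 and C8 are chemically different. The forward reaction must shift the double bond without expelling the allylic silyloxy group, so it has to be a buffered hydridometal isomerization and not an acid- or base-driven one.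

**Key disconnection.** The C6=C(bridge) double bond of 17 is cut as an aldol condensation, giving ketone 7 and aldehyde 13. The neighbouring cut, bridge carbon to pyranone C3 at the aromatic level, would ask a phloroglucinol to choose among equivalent positions and invites double bridging. Here each partner has one reactive site: C6 in 7 and the formyl group in 13. The cut divides the molecule into two fragments of similar size. The forward step needs kinetic deprotonation at C6, survival of the β-silyloxy group, 1,2-addition to the aldehyde and elimination toward the exocyclic position.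

**Ring A.** Chromenone 7 is cut at C4–C4a and O1–C2 into dione 4 and enal 5 (Knoevenagel condensation and oxa-6π closure). Dione 4 is mirror-symmetric and has a single carbon between its carbonyls, so ring A is made without regiochemical choice; on the arene the same annulation would need mono-selectivity. Dione 4 comes from 2 by silylation, and 2 from phloroglucinol 1 by reduction of one carbonyl of its keto tautomer.

**Pyranone aldehyde.** Aldehyde 13 is cut at the C4–O ether bond to chloro aldehyde 12, which comes from pyranone 10 by chloroformylation at C3 and C4. Pyranone 10 is cut at C4–C5 and O1–C2 into pentan-3-one 8 and malonyl dichloride 9. Going through 12 avoids O-alkylation of a 3-formyl-4-hydroxypyranone, whose anion offers three competing oxygens.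

## Roads not taken

Alternative 1: Ring A is cut at C4–C4a and made on the finished aromatic core. Heating the aryl 1,1-dimethylpropargyl ether A2 would trigger a [3,3] shift to an ortho carbon, and enolization, a 1,5-hydrogen shift and oxa-6π closure would then give chromene A1, which is the same compound as 21. Its merits are that everything stays aromatic, no oxidation level has to be adjusted, the step is thermal and neutral, and the two ortho carbons of the para oxygen are equivalent. Its weak points lie before the key step. A2 requires attaching exactly one pyranonylmethyl group to a phloroglucinol with three equivalent carbons, and then etherifying only the para hydroxyl with a tertiary propargyl electrophile beside two other phenols and the acidic pyranone hydroxyl. A1 then needs the same C8 acylation as the chosen route, so nothing is gained at the end. This road is probably shorter to A1 and carries no risk of losing a ring oxygen. The chosen plan sets against it that every ring position is addressed once by construction, with no statistical step and no phenol differentiation.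

Alternative 2: The stereocentre is made, not bought. An iridium catalyst [Ir(cod)(L)][B(C6H3(CF3)2)4], with L a chiral phosphine–oxazoline, would add H2 to the tigloyl ketone A4 and give the (S) ketone A3. Its merits are catalytic stereocontrol and an acyl group in place from the start, so no Friedel–Crafts reaction is needed on a finished chromene; in that respect it is better than the chosen plan. Its weak points are several. It spends its key step on a stereocentre that a commercial acid (22) already supplies. The doubly ortho-substituted aryl ketone A4 is twisted out of conjugation, which makes selectivity uncertain. The epimerizable centre of A3 must then survive acetal removal, chromene annulation with amine and heat, and bridge formation. The placement of ring A and the bridge, including the choice of which hydroxyl closes the pyran, is left unsolved. The chosen plan sets against the early acyl group a stereocentre that enters in the last step and meets no base.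

Alternative 3: The C8–acyl bond is formed by an anionic Fries shift. Iodine–lithium exchange on the tri-ester iodide A6 with t-BuLi would give a C8 anion that takes the acyl group from the neighbouring 7-O ester, giving A5. Its merit is a regiospecific, intramolecular, non-acidic acylation that spares the ring A double bond; this is a real advantage over the last step of the chosen route. Its weak points are iodination and triple esterification beforehand, three equivalents of the chiral acid of which two are discarded, and t-BuLi in the presence of three esters with enolizable stereocentres and a lactone. Two ester cleavages by base then follow with the epimerizable ketone present. It is an endgame only and still needs the triol. The chosen plan sets one step against its four; if Lewis acid proves incompatible with ring A, the fallback for step 11 uses a milder organometallic acylation.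

Key step: step 7

Remark on the chemistry: 7 and everything derived from it up to 17 is racemic at C7, and 17 may be an E/Z mixture; both features vanish when ring B becomes aromatic in step 8, so neither is controlled.

## Route

Step 1
Reactants: 1 benzene-1,3,5-triol (phloroglucinol)
Product: 2 5-hydroxycyclohexane-1,3-dione
Conditions: NaBH4, aq. NaOH (1 equiv), 0 °C → rt; then HCl to pH 3, 0 °C
Reagents that add atoms: none
Why: Borohydride reduction of the keto tautomer of the phloroglucinol anion; once one carbonyl is reduced the remaining 1,3-dione is an enolate and is not reduced further, so the reaction should stop at the dihydro stage, and cold, brief acidification avoids dehydration and rearomatization.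

Step 2
Reactants: 2 5-hydroxycyclohexane-1,3-dione
Product: 4 5-(tert-butyldimethylsilyloxy)cyclohexane-1,3-dione, via bis-silyl enol ether 3 (not isolated)
Conditions: TBSCl (2.3 equiv), imidazole, DMF, 0 °C → rt; then AcOH–THF–H2O, 0 °C
Reagents that add atoms: tert-butyldimethylsilyl chloride, CC(C)(C)[Si](C)(C)Cl
Why: Standard silylation of the secondary alcohol; the enol oxygen is silylated as well, but this vinylogous silyl ester is hydrolysed selectively by dilute acid while the alkyl silyl ether stays (selective cleavage of a silyl enol ether).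

Step 3
Reactants: 4 5-(tert-butyldimethylsilyloxy)cyclohexane-1,3-dione; 5 3-methylbut-2-enal
Product: 7 7-(tert-butyldimethylsilyloxy)-2,2-dimethyl-7,8-dihydro-2H-chromen-5(6H)-one (racemic), via alkylidene dione 6 (not isolated)
Conditions: ethylenediammonium diacetate (10 mol %), MeOH, rt
Reagents that add atoms: none
Why: Knoevenagel condensation at the only carbon between the two carbonyls gives a 1-oxatriene that closes by oxa-6π electrocyclization (formal [3+3] annulation of 1,3-diones with enals); the mirror symmetry of 4 leaves no regiochemical choice, and C7 becomes a stereocentre only as a racemate.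

Step 4
Reactants: 8 pentan-3-one; 9 malonyl dichloride
Product: 10 6-ethyl-4-hydroxy-5-methyl-2H-pyran-2-one
Conditions: neat, 0 °C → rt, 48 h
Reagents that add atoms: none
Why: Known pyranone synthesis from a ketone and malonyl dichloride: C-acylation of the ketone enol followed by O-acylation of the new enol closes the lactone, and the symmetrical ketone can give only one product.

Step 5
Reactants: 10 6-ethyl-4-hydroxy-5-methyl-2H-pyran-2-one
Product: 12 4-chloro-6-ethyl-5-methyl-2-oxo-2H-pyran-3-carbaldehyde, via iminium chloride 11 (not isolated)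
Conditions: POCl3, DMF, 0 → 60 °C; then ice–water
Reagents that add atoms: N,N-dimethylformamide, CN(C)C=O; phosphoryl chloride, O=P(Cl)(Cl)Cl; water, O
Why: Vilsmeier–Haack chloroformylation as established for 4-hydroxy-2-pyranones and 4-hydroxycoumarins: the nucleophilic C3 is formylated and the 4-hydroxyl is exchanged for chloride, C5 being blocked by its methyl group.

Step 6
Reactants: 12 4-chloro-6-ethyl-5-methyl-2-oxo-2H-pyran-3-carbaldehyde
Product: 13 6-ethyl-5-methyl-2-oxo-4-[2-(trimethylsilyl)ethoxy]-2H-pyran-3-carbaldehyde
Conditions: Me3SiCH2CH2OH, Et3N, CH2Cl2, 0 °C → rt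
Reagents that add atoms: 2-(trimethylsilyl)ethanol, C[Si](C)(C)CCO
Why: Addition–elimination at C4 of a vinylogous acid chloride activated by both the aldehyde and the lactone carbonyl, the usual reaction of 4-chloro-3-formyl-2-pyranones and -coumarins with O-, N- and S-nucleophiles.

Step 7
Reactants: 7 7-(tert-butyldimethylsilyloxy)-2,2-dimethyl-7,8-dihydro-2H-chromen-5(6H)-one (racemic); 13 6-ethyl-5-methyl-2-oxo-4-[2-(trimethylsilyl)ethoxy]-2H-pyran-3-carbaldehyde
Product: 17 7-(tert-butyldimethylsilyloxy)-6-({6-ethyl-5-methyl-2-oxo-4-[2-(trimethylsilyl)ethoxy]-2H-pyran-3-yl}methylidene)-2,2-dimethyl-7,8-dihydro-2H-chromen-5(6H)-one (racemic; alkene geometry not fixed), via lithium enolate 14 (not isolated), via lithium aldolate 15 (not isolated), via aldol mesylate 16 (not isolated)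
Conditions: LiN(iPr)2, THF, −78 °C; 13, −78 °C; MsCl then Et3N, −78 → 0 °C
Reagents that add atoms: none
Why: LiN(iPr)2 removes a C6 hydrogen of 7 irreversibly at −78 °C, because C6 is the only α′ carbon of the vinylogous ester (C4a has no hydrogen and the γ-carbon C8 is deprotonated only under equilibrating conditions), giving the cross-conjugated lithium enolate 14. The enolate adds 1,2 to the aldehyde of 13, the most electrophilic site of the pyranone at this temperature, to give aldolate 15, which is captured at once as mesylate 16 so that it can neither revert nor take over the silyl group from O7. Et3N then removes the remaining C6 hydrogen and the mesylate, by far the better of the two β-leaving groups, departs (E1cB) to give the exocyclic enone 17. The closest known reaction type is the kinetic α′-aldol reaction of 3-alkoxycyclohex-2-enone enolates (Stork–Danheiser enolates) followed by mesylate elimination to a 6-alkylidene enone. No ring is closed. No lasting stereocentre is created: the carbinol and C6 centres are destroyed in the elimination, C7 stays racemic, and the alkene geometry (E expected, pyranone away from the carbonyl) is erased in step 8. The step needs site selectivity for C6 over C8, secured by the kinetic base and the blocked C4a, and retention of the 7-silyloxy group, secured by keeping the enolate at −78 °C, where the poor silyloxide leaving group is not expelled.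

Step 8
Reactants: 17 7-(tert-butyldimethylsilyloxy)-6-({6-ethyl-5-methyl-2-oxo-4-[2-(trimethylsilyl)ethoxy]-2H-pyran-3-yl}methylidene)-2,2-dimethyl-7,8-dihydro-2H-chromen-5(6H)-one
Product: 19 3-{[7-(tert-butyldimethylsilyloxy)-5-hydroxy-2,2-dimethyl-2H-chromen-6-yl]methyl}-6-ethyl-5-methyl-4-[2-(trimethylsilyl)ethoxy]-2H-pyran-2-one, via dienone tautomer 18 (not isolated)
Conditions: RhCl3·3H2O (10 mol %), NaHCO3, EtOH–THF, 70 °C
Reagents that add atoms: none
Why: Rhodium-catalysed isoaromatization of a 6-alkylidenecyclohex-2-enone: a hydridorhodium species adds across the exocyclic double bond with hydrogen going to the bridge carbon, the metal sits on the face of C6 opposite the bulky silyloxy group and hence syn to the C7 hydrogen, and β-hydride elimination gives the C6=C7 enol ether 18, which enolizes to the phenol; NaHCO3 holds back the HCl that could ionize the allylic silyl ether.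

Step 9
Reactants: 19 3-{[7-(tert-butyldimethylsilyloxy)-5-hydroxy-2,2-dimethyl-2H-chromen-6-yl]methyl}-6-ethyl-5-methyl-4-[2-(trimethylsilyl)ethoxy]-2H-pyran-2-one
Product: 21 3-[(5,7-dihydroxy-2,2-dimethyl-2H-chromen-6-yl)methyl]-6-ethyl-4-hydroxy-5-methyl-2H-pyran-2-one, via trimethylsilylethyl ether 20 (not isolated)
Conditions: Bu4NF (3 equiv), THF, 0 °C → rt, Ar; aq. NH4Cl
Reagents that add atoms: none
Why: Fluoride cleaves the aryl silyl ether first and then the 2-(trimethylsilyl)ethyl group by β-elimination (ethene and Me3SiF), as with trimethylsilylethyl esters, the pyranone oxygen leaving as a carboxylate-like anion.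

Step 10
Reactants: 22 (S)-2-methylbutanoic acid
Product: 23 (S)-2-methylbutanoyl chloride
Conditions: (COCl)2, DMF (cat.), CH2Cl2, 0 °C → rt; used crude
Reagents that add atoms: oxalyl chloride, O=C(Cl)C(=O)Cl
Why: Acid chloride formation through the catalytic chloroiminium species without amine base, so that no ketene forms and the α-stereocentre is kept.

Step 11
Reactants: 21 3-[(5,7-dihydroxy-2,2-dimethyl-2H-chromen-6-yl)methyl]-6-ethyl-4-hydroxy-5-methyl-2H-pyran-2-one; 23 (S)-2-methylbutanoyl chloride
Product: 24 3-({5,7-dihydroxy-2,2-dimethyl-8-[(2S)-2-methylbutanoyl]-2H-chromen-6-yl}methyl)-6-ethyl-4-hydroxy-5-methyl-2H-pyran-2-one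
Conditions: AlCl3 (4 equiv), CH2Cl2–MeNO2, −10 → 0 °C; then cold 1 M HCl
Reagents that add atoms: none
Why: Friedel–Crafts acylation of a phloroglucinol nucleus at its only free carbon C8, activated by O1 and 7-OH (ortho) and 5-OH (para); ring C has no free carbon and any O-acyl groups are hydrolysed on work-up, and at low temperature neither the acylium ion nor the product ketone should enolize, so the (S) configuration of 22 is carried over unchanged.

## Compound list

1 | benzene-1,3,5-triol (phloroglucinol) | Oc1cc(O)cc(O)c1 | starting material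
2 | 5-hydroxycyclohexane-1,3-dione | O=C1CC(O)CC(=O)C1 | intermediate
3 | 3,5-bis(tert-butyldimethylsilyloxy)cyclohex-2-en-1-one (racemic) | CC(C)(C)[Si](C)(C)OC1=CC(=O)CC(O[Si](C)(C)C(C)(C)C)C1 | intermediate (not isolated)
4 | 5-(tert-butyldimethylsilyloxy)cyclohexane-1,3-dione | O=C1CC(O[Si](C)(C)C(C)(C)C)CC(=O)C1 | intermediate
5 | 3-methylbut-2-enal | CC(C)=CC=O | starting material
6 | 5-(tert-butyldimethylsilyloxy)-2-(3-methylbut-2-en-1-ylidene)cyclohexane-1,3-dione | CC(C)=CC=C1C(=O)CC(O[Si](C)(C)C(C)(C)C)CC1=O | intermediate (not isolated)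
7 | 7-(tert-butyldimethylsilyloxy)-2,2-dimethyl-7,8-dihydro-2H-chromen-5(6H)-one (racemic) | CC1(C)C=CC2=C(O1)CC(O[Si](C)(C)C(C)(C)C)CC2=O | intermediate
8 | pentan-3-one | CCC(=O)CC | starting material
9 | malonyl dichloride | O=C(Cl)CC(=O)Cl | starting material
10 | 6-ethyl-4-hydroxy-5-methyl-2H-pyran-2-one | CCc1oc(=O)cc(O)c1C | intermediate
11 | N-[(4-chloro-6-ethyl-5-methyl-2-oxo-2H-pyran-3-yl)methylidene]-N-methylmethanaminium chloride | CCc1oc(=O)c(C=[N+](C)C)c(Cl)c1C.[Cl-] | intermediate (not isolated)
12 | 4-chloro-6-ethyl-5-methyl-2-oxo-2H-pyran-3-carbaldehyde | CCc1oc(=O)c(C=O)c(Cl)c1C | intermediate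
13 | 6-ethyl-5-methyl-2-oxo-4-[2-(trimethylsilyl)ethoxy]-2H-pyran-3-carbaldehyde | CCc1oc(=O)c(C=O)c(OCC[Si](C)(C)C)c1C | intermediate
14 | lithium 7-(tert-butyldimethylsilyloxy)-2,2-dimethyl-7,8-dihydro-2H-chromen-5-olate (racemic) | [Li+].[O-]C1=CC(O[Si](C)(C)C(C)(C)C)CC2=C1C=CC(C)(C)O2 | intermediate (not isolated)
15 | lithium [7-(tert-butyldimethylsilyloxy)-2,2-dimethyl-5-oxo-5,6,7,8-tetrahydro-2H-chromen-6-yl]{6-ethyl-5-methyl-2-oxo-4-[2-(trimethylsilyl)ethoxy]-2H-pyran-3-yl}methanolate (mixture of diastereomers) | [Li+].CCc1oc(=O)c(C([O-])C2C(O[Si](C)(C)C(C)(C)C)CC3=C(C=CC(C)(C)O3)C2=O)c(OCC[Si](C)(C)C)c1C | intermediate (not isolated)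
16 | [7-(tert-butyldimethylsilyloxy)-2,2-dimethyl-5-oxo-5,6,7,8-tetrahydro-2H-chromen-6-yl]{6-ethyl-5-methyl-2-oxo-4-[2-(trimethylsilyl)ethoxy]-2H-pyran-3-yl}methyl methanesulfonate (mixture of diastereomers) | CCc1oc(=O)c(C(OS(C)(=O)=O)C2C(O[Si](C)(C)C(C)(C)C)CC3=C(C=CC(C)(C)O3)C2=O)c(OCC[Si](C)(C)C)c1C | intermediate (not isolated)
17 | 7-(tert-butyldimethylsilyloxy)-6-({6-ethyl-5-methyl-2-oxo-4-[2-(trimethylsilyl)ethoxy]-2H-pyran-3-yl}methylidene)-2,2-dimethyl-7,8-dihydro-2H-chromen-5(6H)-one (racemic, alkene geometry not fixed) | CCc1oc(=O)c(C=C2C(O[Si](C)(C)C(C)(C)C)CC3=C(C=CC(C)(C)O3)C2=O)c(OCC[Si](C)(C)C)c1C | intermediate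
18 | 7-(tert-butyldimethylsilyloxy)-6-({6-ethyl-5-methyl-2-oxo-4-[2-(trimethylsilyl)ethoxy]-2H-pyran-3-yl}methyl)-2,2-dimethyl-2H-chromen-5(8H)-one | CCc1oc(=O)c(CC2=C(O[Si](C)(C)C(C)(C)C)CC3=C(C=CC(C)(C)O3)C2=O)c(OCC[Si](C)(C)C)c1C | intermediate (not isolated)
19 | 3-{[7-(tert-butyldimethylsilyloxy)-5-hydroxy-2,2-dimethyl-2H-chromen-6-yl]methyl}-6-ethyl-5-methyl-4-[2-(trimethylsilyl)ethoxy]-2H-pyran-2-one | CCc1oc(=O)c(Cc2c(O)c3C=CC(C)(C)Oc3cc2O[Si](C)(C)C(C)(C)C)c(OCC[Si](C)(C)C)c1C | intermediate
20 | 3-[(5,7-dihydroxy-2,2-dimethyl-2H-chromen-6-yl)methyl]-6-ethyl-5-methyl-4-[2-(trimethylsilyl)ethoxy]-2H-pyran-2-one | CCc1oc(=O)c(Cc2c(O)c3C=CC(C)(C)Oc3cc2O)c(OCC[Si](C)(C)C)c1C | intermediate (not isolated)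
21 | 3-[(5,7-dihydroxy-2,2-dimethyl-2H-chromen-6-yl)methyl]-6-ethyl-4-hydroxy-5-methyl-2H-pyran-2-one | CCc1oc(=O)c(Cc2c(O)c3C=CC(C)(C)Oc3cc2O)c(O)c1C | intermediate
22 | (S)-2-methylbutanoic acid | CC[C@H](C)C(=O)O | starting material
23 | (S)-2-methylbutanoyl chloride | CC[C@H](C)C(=O)Cl | intermediate
24 | 3-({5,7-dihydroxy-2,2-dimethyl-8-[(2S)-2-methylbutanoyl]-2H-chromen-6-yl}methyl)-6-ethyl-4-hydroxy-5-methyl-2H-pyran-2-one | CCc1oc(=O)c(Cc2c(O)c3c(c(C(=O)[C@@H](C)CC)c2O)OC(C)(C)C=C3)c(O)c1C | target

## Step count and least certain steps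

Total: 11 steps. Longest linear sequence: 7 steps (steps 1, 2, 3, 7, 8, 9 and 11 from 1; the pyranone branch through steps 4, 5, 6 is equally long).

**Step 7 (key step).** The most likely failure is expulsion of the 7-silyloxy group from the C6 lithium enolate (E1cB) if the enolate warms or the addition is slow. Silyl transfer from O7 to the aldolate oxygen and proton transfer from the 6-ethyl group of 13 to the enolate are further risks. The fallback replaces the basic lithium enolate by a neutral silyl enol ether and sets out from 7. Deprotonation with LiN(iPr)2 in the presence of Me3SiCl (internal quench, THF, −78 °C) would give 7-(tert-butyldimethylsilyloxy)-2,2-dimethyl-5-(trimethylsilyloxy)-7,8-dihydro-2H-chromene F1, a Danishefsky-type diene that is nucleophilic at C6. Mukaiyama aldol addition to 13 (BF3·OEt2, CH2Cl2, −78 °C) would give the neutral aldol 7-(tert-butyldimethylsilyloxy)-6-[{6-ethyl-5-methyl-2-oxo-4-[2-(trimethylsilyl)ethoxy]-2H-pyran-3-yl}(hydroxy)methyl]-2,2-dimethyl-7,8-dihydro-2H-chromen-5(6H)-one F2. MsCl and Et3N would then lead through mesylate 16 back to the route at 17.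

**Step 8.** The most likely failure is loss of the C7 oxygen, either by ionization of the allylic silyl ether assisted by the electron-rich pyranone, or by β-silyloxy elimination from the alkylrhodium intermediate when the metal adds syn to the silyloxy group. Failure of the hydride to insert into the hindered, donor-substituted alkene is the other risk. The fallback gives up the isomerization for a reduction–oxidation pair and sets out from 17. Conjugate reduction with [(Ph3P)CuH]6 (toluene, rt) would give 7-(tert-butyldimethylsilyloxy)-6-({6-ethyl-5-methyl-2-oxo-4-[2-(trimethylsilyl)ethoxy]-2H-pyran-3-yl}methyl)-2,2-dimethyl-7,8-dihydro-2H-chromen-5(6H)-one F3. HF·pyridine buffered with pyridine (THF, 0 °C) would free the alcohol 6-({6-ethyl-5-methyl-2-oxo-4-[2-(trimethylsilyl)ethoxy]-2H-pyran-3-yl}methyl)-7-hydroxy-2,2-dimethyl-7,8-dihydro-2H-chromen-5(6H)-one F4. Dess–Martin periodinane (NaHCO3, CH2Cl2) would oxidize it to 6-({6-ethyl-5-methyl-2-oxo-4-[2-(trimethylsilyl)ethoxy]-2H-pyran-3-yl}methyl)-2,2-dimethyl-2H-chromene-5,7(6H,8H)-dione F5. F5 is the keto form of 20 and should enolize to it, which is where the route is rejoined; Bu4NF as in step 9 then gives 21.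

**Step 11.** The most likely failure is attack of HCl or the Lewis acid on the electron-rich C3=C4 bond of ring A (hydrochlorination, oligomerization). Acid cleavage of the CH2 bridge and partial racemization through enolization of the acylium ion or the complexed ketone are further risks. The fallback replaces electrophilic substitution by a cross-coupling and sets out from 19. Iodination para to the free phenol (N-iodosuccinimide, CH2Cl2, 0 °C) would give 3-{[7-(tert-butyldimethylsilyloxy)-5-hydroxy-8-iodo-2,2-dimethyl-2H-chromen-6-yl]methyl}-6-ethyl-5-methyl-4-[2-(trimethylsilyl)ethoxy]-2H-pyran-2-one F6. Silylation (TBSCl, imidazole, DMF) would give 3-{[5,7-bis(tert-butyldimethylsilyloxy)-8-iodo-2,2-dimethyl-2H-chromen-6-yl]methyl}-6-ethyl-5-methyl-4-[2-(trimethylsilyl)ethoxy]-2H-pyran-2-one F7. Zinc insertion (Zn dust, LiCl, THF, 40 °C) would give [5,7-bis(tert-butyldimethylsilyloxy)-6-({6-ethyl-5-methyl-2-oxo-4-[2-(trimethylsilyl)ethoxy]-2H-pyran-3-yl}methyl)-2,2-dimethyl-2H-chromen-8-yl]zinc iodide F8. Coupling with 23 under Pd(PPh3)4 (zerovalent palladium, THF, rt) would give 3-({5,7-bis(tert-butyldimethylsilyloxy)-2,2-dimethyl-8-[(2S)-2-methylbutanoyl]-2H-chromen-6-yl}methyl)-6-ethyl-5-methyl-4-[2-(trimethylsilyl)ethoxy]-2H-pyran-2-one F9. Bu4NF buffered with AcOH would then return to the route at 24.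

**Step 6.** The most likely failure is diversion of the alcohol to the aldehyde or lactone carbonyl, or hydrolysis of the very electrophilic chloro aldehyde and its product by traces of water. The fallback reverses the polarity of the ether formation and sets out from 12. Deliberate hydrolysis (aq. NaOAc, THF, rt) would give 6-ethyl-4-hydroxy-5-methyl-2-oxo-2H-pyran-3-carbaldehyde F10. Mitsunobu alkylation of this acidic enol with 2-(trimethylsilyl)ethanol (PPh3, diisopropyl azodicarboxylate, THF, 0 °C) would return to the route at 13.

## Further compounds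

F1 | step 7 | 7-(tert-butyldimethylsilyloxy)-2,2-dimethyl-5-(trimethylsilyloxy)-7,8-dihydro-2H-chromene (racemic) | C[Si](C)(C)OC1=CC(O[Si](C)(C)C(C)(C)C)CC2=C1C=CC(C)(C)O2
F2 | step 7 | 7-(tert-butyldimethylsilyloxy)-6-[{6-ethyl-5-methyl-2-oxo-4-[2-(trimethylsilyl)ethoxy]-2H-pyran-3-yl}(hydroxy)methyl]-2,2-dimethyl-7,8-dihydro-2H-chromen-5(6H)-one (mixture of diastereomers) | CCc1oc(=O)c(C(O)C2C(O[Si](C)(C)C(C)(C)C)CC3=C(C=CC(C)(C)O3)C2=O)c(OCC[Si](C)(C)C)c1C
F3 | step 8 | 7-(tert-butyldimethylsilyloxy)-6-({6-ethyl-5-methyl-2-oxo-4-[2-(trimethylsilyl)ethoxy]-2H-pyran-3-yl}methyl)-2,2-dimethyl-7,8-dihydro-2H-chromen-5(6H)-one (mixture of diastereomers) | CCc1oc(=O)c(CC2C(O[Si](C)(C)C(C)(C)C)CC3=C(C=CC(C)(C)O3)C2=O)c(OCC[Si](C)(C)C)c1C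
F4 | step 8 | 6-({6-ethyl-5-methyl-2-oxo-4-[2-(trimethylsilyl)ethoxy]-2H-pyran-3-yl}methyl)-7-hydroxy-2,2-dimethyl-7,8-dihydro-2H-chromen-5(6H)-one (mixture of diastereomers) | CCc1oc(=O)c(CC2C(O)CC3=C(C=CC(C)(C)O3)C2=O)c(OCC[Si](C)(C)C)c1C
F5 | step 8 | 6-({6-ethyl-5-methyl-2-oxo-4-[2-(trimethylsilyl)ethoxy]-2H-pyran-3-yl}methyl)-2,2-dimethyl-2H-chromene-5,7(6H,8H)-dione | CCc1oc(=O)c(CC2C(=O)CC3=C(C=CC(C)(C)O3)C2=O)c(OCC[Si](C)(C)C)c1C
F6 | step 11 | 3-{[7-(tert-butyldimethylsilyloxy)-5-hydroxy-8-iodo-2,2-dimethyl-2H-chromen-6-yl]methyl}-6-ethyl-5-methyl-4-[2-(trimethylsilyl)ethoxy]-2H-pyran-2-one | CCc1oc(=O)c(Cc2c(O)c3C=CC(C)(C)Oc3c(I)c2O[Si](C)(C)C(C)(C)C)c(OCC[Si](C)(C)C)c1C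
F7 | step 11 | 3-{[5,7-bis(tert-butyldimethylsilyloxy)-8-iodo-2,2-dimethyl-2H-chromen-6-yl]methyl}-6-ethyl-5-methyl-4-[2-(trimethylsilyl)ethoxy]-2H-pyran-2-one | CCc1oc(=O)c(Cc2c(O[Si](C)(C)C(C)(C)C)c3C=CC(C)(C)Oc3c(I)c2O[Si](C)(C)C(C)(C)C)c(OCC[Si](C)(C)C)c1C
F8 | step 11 | [5,7-bis(tert-butyldimethylsilyloxy)-6-({6-ethyl-5-methyl-2-oxo-4-[2-(trimethylsilyl)ethoxy]-2H-pyran-3-yl}methyl)-2,2-dimethyl-2H-chromen-8-yl]zinc iodide | CCc1oc(=O)c(Cc2c(O[Si](C)(C)C(C)(C)C)c3C=CC(C)(C)Oc3c([Zn]I)c2O[Si](C)(C)C(C)(C)C)c(OCC[Si](C)(C)C)c1C
F9 | step 11 | 3-({5,7-bis(tert-butyldimethylsilyloxy)-2,2-dimethyl-8-[(2S)-2-methylbutanoyl]-2H-chromen-6-yl}methyl)-6-ethyl-5-methyl-4-[2-(trimethylsilyl)ethoxy]-2H-pyran-2-one | CCc1oc(=O)c(Cc2c(O[Si](C)(C)C(C)(C)C)c3C=CC(C)(C)Oc3c(C(=O)[C@@H](C)CC)c2O[Si](C)(C)C(C)(C)C)c(OCC[Si](C)(C)C)c1C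
F10 | step 6 | 6-ethyl-4-hydroxy-5-methyl-2-oxo-2H-pyran-3-carbaldehyde | CCc1oc(=O)c(C=O)c(O)c1C
A1 | alternative 1 | 3-[(5,7-dihydroxy-2,2-dimethyl-2H-chromen-6-yl)methyl]-6-ethyl-4-hydroxy-5-methyl-2H-pyran-2-one | CCc1oc(=O)c(Cc2c(O)cc3OC(C)(C)C=Cc3c2O)c(O)c1C
A2 | alternative 1 | 3-{[2,6-dihydroxy-4-(2-methylbut-3-yn-2-yloxy)phenyl]methyl}-6-ethyl-4-hydroxy-5-methyl-2H-pyran-2-one | CCc1oc(=O)c(Cc2c(O)cc(OC(C)(C)C#C)cc2O)c(O)c1C
A3 | alternative 2 | (2S)-2-methyl-1-[2,4,6-tris(methoxymethoxy)phenyl]butan-1-one | CC[C@H](C)C(=O)c1c(OCOC)cc(OCOC)cc1OCOC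
A4 | alternative 2 | (2E)-2-methyl-1-[2,4,6-tris(methoxymethoxy)phenyl]but-2-en-1-one | C/C=C(\C)C(=O)c1c(OCOC)cc(OCOC)cc1OCOC
A5 | alternative 3 | 6-({6-ethyl-5-methyl-4-[(2S)-2-methylbutanoyloxy]-2-oxo-2H-pyran-3-yl}methyl)-7-hydroxy-2,2-dimethyl-8-[(2S)-2-methylbutanoyl]-2H-chromen-5-yl (2S)-2-methylbutanoate | CCc1oc(=O)c(Cc2c(OC(=O)[C@@H](C)CC)c3C=CC(C)(C)Oc3c(C(=O)[C@@H](C)CC)c2O)c(OC(=O)[C@@H](C)CC)c1C
A6 | alternative 3 | 6-({6-ethyl-5-methyl-4-[(2S)-2-methylbutanoyloxy]-2-oxo-2H-pyran-3-yl}methyl)-8-iodo-2,2-dimethyl-2H-chromene-5,7-diyl bis[(2S)-2-methylbutanoate] | CCc1oc(=O)c(Cc2c(OC(=O)[C@@H](C)CC)c3C=CC(C)(C)Oc3c(I)c2OC(=O)[C@@H](C)CC)c(OC(=O)[C@@H](C)CC)c1C
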